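**Plan**

- Rings: A = methylcyclopentane, B = cyclooctene, C = cyclohexane, D = isopropylcyclopentane. Retrosynthesis: the ring B methyl stereocentre goes back to an exocyclic methylene, and the ring B CH2 next to ring A to a disposable carbinol. The two ring B bonds flanking the resulting CH2–C(=CH2)–CH unit (one to that carbinol carbon, one to the tertiary carbinol carbon shared by rings B and C) are then cut together, opening rings B and C. Last, the ketone–CH2 bond to ring D is cut.
- Enabling feature: in ring B the carbons CH2–CH(CH3)–CH form an isobutene-type unit (central carbon = the methyl-bearing one), a latent 2-methylenepropane-1,3-diyl dianion. It lies between two carbons that can both be carbonyl carbons: the B/C-fusion carbinol carbon (a ketone beside the tetrasubstituted ring A/B alkene) and the CH2 next to ring A (an aldehyde).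
- Forward: a ring D iodide (8 steps) and a ring A lactone (5 steps) are joined by alkyllithium addition to the lactone, whose ring fixes the Z-enone geometry. Cross-metathesis installs a 1,1-bis(bromomethyl)alkene, and one indium-mediated double allylation closes ring C, then ring B. Deoxygenation and hydrogenation finish.
- Stereochemistry: ring D comes from the single stereocentre of a terpene (Claisen rearrangement and hydroboration both steered by the isopropyl group). Ring A comes from a ligand-controlled conjugate methylation and a trans-selective aldol. The tertiary carbinol and adjacent CH come from the chair transition state of the first allylation, and the ring B methyl from hydroxyl-directed hydrogenation.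

Key step: step 17

Remark: in step 9 the ligand enantiomer is taken to be the one that gives the (R)-configured β-methyl enolate; keto aldehyde 24 is assumed to last long enough in neutral aqueous THF for the first, fast ring closure.

**Route**

Step 1
Reactants: 1 (S)-limonene
Product: 2 (4S)-1-methyl-4-(propan-2-yl)cyclohex-1-ene
Conditions: H2 (1 atm), RhCl(PPh3)3 (cat.), benzene, rt
Reagents that add atoms: none
Why: Homogeneous hydrogenation with RhCl(PPh3)3 should reduce the 1,1-disubstituted alkene much faster than the trisubstituted ring alkene, and the stereocentre is not touched.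

Step 2
Reactants: 2 (4S)-1-methyl-4-(propan-2-yl)cyclohex-1-ene
Product: 4 (3S)-6-oxo-3-(propan-2-yl)heptanal, via secondary ozonide 3 (not isolated)
Conditions: O3, CH2Cl2, −78 °C; then Me2S, −78 °C to rt
Reagents that add atoms: ozone ([O-][O+]=O)
Why: Ozonolysis with reductive work-up cleaves the only C=C bond and opens the six-membered ring to the keto aldehyde; the β-stereocentre cannot epimerise.

Step 3
Reactants: 4 (3S)-6-oxo-3-(propan-2-yl)heptanal
Product: 5 (5R)-2-methyl-5-(propan-2-yl)cyclopent-1-ene-1-carbaldehyde
Conditions: piperidine (cat.), AcOH (cat.), toluene, 80 °C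
Reagents that add atoms: none
Why: Intramolecular aldol condensation through the aldehyde-derived enamine (five-membered closure onto the methyl ketone, then dehydration) should give the ring D cyclopentene carbaldehyde; the isopropyl-bearing centre is not enolisable.

Step 4
Reactants: 5 (5R)-2-methyl-5-(propan-2-yl)cyclopent-1-ene-1-carbaldehyde
Product: 6 [(5R)-2-methyl-5-(propan-2-yl)cyclopent-1-en-1-yl]methanol
Conditions: NaBH4, CeCl3·7H2O, MeOH, 0 °C
Reagents that add atoms: none
Why: Luche reduction gives clean 1,2-reduction of the enal to the allylic alcohol.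

Step 5
Reactants: 6 [(5R)-2-methyl-5-(propan-2-yl)cyclopent-1-en-1-yl]methanol
Product: 8 methyl 2-[(1R,3R)-1-methyl-2-methylidene-3-(propan-2-yl)cyclopentyl]acetate, via mixed ketene acetal 7 (not isolated)
Conditions: MeC(OMe)3, EtCO2H (cat.), xylene, 140 °C, MeOH distilled off
Reagents that add atoms: trimethyl orthoacetate (CC(OC)(OC)OC)
Why: Johnson–Claisen rearrangement: the ketene acetal should undergo the chair [3,3] shift on the ring face opposite the adjacent isopropyl group, creating the quaternary methyl-bearing centre with the acetate arm trans to isopropyl and leaving an exocyclic methylene.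

Step 6
Reactants: 8 methyl 2-[(1R,3R)-1-methyl-2-methylidene-3-(propan-2-yl)cyclopentyl]acetate
Product: 10 methyl 2-[(1R,2S,3R)-2-(iodomethyl)-1-methyl-3-(propan-2-yl)cyclopentyl]acetate, via B-alkyl-9-BBN adduct 9 (not isolated)
Conditions: 9-BBN, THF, 0 °C to rt; then NaOMe, I2, MeOH, 0 °C
Reagents that add atoms: iodine (II)
Why: Hydroboration by the bulky borane puts boron on the terminal carbon and should deliver hydrogen to the ring carbon from the face opposite the isopropyl and methyl groups, so the new CH2 arm is cis to isopropyl and trans to the acetate arm; base-promoted iodinolysis of the primary B–C bond then gives the iodide.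

Step 7
Reactants: 10 methyl 2-[(1R,2S,3R)-2-(iodomethyl)-1-methyl-3-(propan-2-yl)cyclopentyl]acetate
Product: 11 2-[(1R,2S,3R)-2-(iodomethyl)-1-methyl-3-(propan-2-yl)cyclopentyl]acetaldehyde
Conditions: i-Bu2AlH, CH2Cl2, −78 °C
Reagents that add atoms: none
Why: Low-temperature i-Bu2AlH reduction of the ester should stop at the aldehyde through the stable tetrahedral aluminate, and the hindered primary iodide is inert.

Step 8
Reactants: 11 2-[(1R,2S,3R)-2-(iodomethyl)-1-methyl-3-(propan-2-yl)cyclopentyl]acetaldehyde
Product: 12 (1R,2S,3R)-2-(iodomethyl)-1-methyl-3-(propan-2-yl)-1-(prop-2-en-1-yl)cyclopentane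
Conditions: Ph3PCH3Br, KN(SiMe3)2, THF, −78 to 0 °C
Reagents that add atoms: methyltriphenylphosphonium bromide (C[P+](c1ccccc1)(c1ccccc1)c1ccccc1.[Br-])
Why: Wittig methylenation of the unhindered aldehyde; the β-branched primary iodide is too hindered to alkylate the ylide at low temperature.

Step 9
Reactants: 13 cyclopent-2-en-1-one
Product: 15 trimethyl{[(3R)-3-methylcyclopent-1-en-1-yl]oxy}silane, via methylzinc enolate 14 (not isolated)
Conditions: Me2Zn, Cu(OTf)2 (cat.), chiral peptide-derived phosphine ligand (cat.), toluene, −30 °C; then Me3SiOTf, −30 to 0 °C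
Reagents that add atoms: dimethylzinc (C[Zn]C); trimethylsilyl trifluoromethanesulfonate (C[Si](C)(C)OS(=O)(=O)C(F)(F)F)
Why: Copper-catalysed asymmetric conjugate addition sets the methyl-bearing stereocentre by ligand control, and O-silylation traps the regiodefined zinc enolate.

Step 10
Reactants: 15 trimethyl{[(3R)-3-methylcyclopent-1-en-1-yl]oxy}silane
Product: 16 (2R,3R)-2-(hydroxymethyl)-3-methylcyclopentan-1-one
Conditions: aqueous HCHO, Sc(OTf)3 (cat.), THF/H2O, rt
Reagents that add atoms: formaldehyde (C=O)
Why: Lewis-acid-catalysed Mukaiyama aldol reaction with aqueous formaldehyde; the electrophile should enter trans to the adjacent methyl group.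

Step 11
Reactants: 16 (2R,3R)-2-(hydroxymethyl)-3-methylcyclopentan-1-one
Product: 17 [(1R,2R)-2-methyl-5-oxocyclopentyl]methyl 2-bromopropanoate (both epimers at the CHBr carbon)
Conditions: 2-bromopropanoyl bromide, pyridine, CH2Cl2, −40 to 0 °C
Reagents that add atoms: 2-bromopropanoyl bromide (CC(Br)C(=O)Br)
Why: O-acylation of the primary alcohol under mild base should not trigger β-elimination of the β-acyloxy ketone.

Step 12
Reactants: 17 [(1R,2R)-2-methyl-5-oxocyclopentyl]methyl 2-bromopropanoate
Product: 18 (7R,7aR)-4a-hydroxy-4,7-dimethylhexahydrocyclopenta[c]pyran-3(1H)-one (mixture at C4 and C4a)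
Conditions: SmI2, THF, −78 °C
Reagents that add atoms: none
Why: Samarium Reformatsky reaction: the samarium enolate adds intramolecularly to the ring ketone through a six-membered chelate and closes the δ-lactone; the two new centres are removed in the next step.

Step 13
Reactants: 18 (7R,7aR)-4a-hydroxy-4,7-dimethylhexahydrocyclopenta[c]pyran-3(1H)-one
Product: 20 (7R,7aS)-4,7-dimethyl-5,6,7,7a-tetrahydrocyclopenta[c]pyran-3(1H)-one, via tertiary trifluoroacetate 19 (not isolated)
Conditions: (CF3CO)2O, Et3N, DMAP (cat.), CH2Cl2, 0 °C; then DBU, rt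
Reagents that add atoms: none
Why: Acylation of the tertiary alcohol then E1cB elimination through the lactone enolate should give the conjugated tetrasubstituted alkene, whose geometry (carbonyl cis to the CH–CH2O carbon) is fixed by the lactone ring.

Step 14
Reactants: 12 (1R,2S,3R)-2-(iodomethyl)-1-methyl-3-(propan-2-yl)-1-(prop-2-en-1-yl)cyclopentane; 20 (7R,7aS)-4,7-dimethyl-5,6,7,7a-tetrahydrocyclopenta[c]pyran-3(1H)-one
Product: 22 (3Z)-3-[(2S,3R)-2-(hydroxymethyl)-3-methylcyclopentylidene]-1-[(1S,2R,5R)-2-methyl-5-(propan-2-yl)-2-(prop-2-en-1-yl)cyclopentyl]butan-2-one, via primary alkyllithium 21 (not isolated)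
Conditions: t-BuLi (2.1 equiv), Et2O/pentane, −78 °C; then 20, −78 °C; AcOH quench at −78 °C
Reagents that add atoms: none
Why: Iodine–lithium exchange then 1,2-addition to the lactone carbonyl (ketone synthesis by acyl substitution); the lithium hemiketal should persist at −78 °C and collapse on quench, and the enone geometry is inherited from the lactone.

Step 15
Reactants: 22 (3Z)-3-[(2S,3R)-2-(hydroxymethyl)-3-methylcyclopentylidene]-1-[(1S,2R,5R)-2-methyl-5-(propan-2-yl)-2-(prop-2-en-1-yl)cyclopentyl]butan-2-one
Product: 23 bis(bromomethyl)alkene (22 in which the allyl group CH2–CH=CH2 has become CH2–CH=C(CH2Br)2)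
Conditions: 3-bromo-2-(bromomethyl)prop-1-ene (excess), second-generation Hoveyda–Grubbs catalyst RuCl2(H2IMes)(=CH-C6H4-2-O-i-Pr) (cat.), CH2Cl2, 40 °C
Reagents that add atoms: 3-bromo-2-(bromomethyl)prop-1-ene (C=C(CBr)CBr)
Why: Olefin cross-metathesis of the terminal alkene with an excess of the 1,1-disubstituted partner should give the trisubstituted alkene and ethene; the tetrasubstituted enone alkene is inert.

Step 16
Reactants: 23 bis(bromomethyl)alkene
Product: 24 Z-keto aldehyde (23 with the ring A CH2OH oxidised to CHO)
Conditions: Dess–Martin periodinane, NaHCO3, CH2Cl2, 0 °C; crude product used at once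
Reagents that add atoms: none
Why: Dess–Martin oxidation of the primary alcohol under buffered, non-basic conditions spares the allylic bromides and limits enolisation of the sensitive aldehyde.

Step 17
Reactants: 24 Z-keto aldehyde
Product: 26 tetracyclic diol (target skeleton with an exocyclic methylene at the ring B methyl-bearing carbon and OH on the ring B carbon next to ring A; both epimers at that carbinol), via ring C bromo aldehyde 25 (not isolated)
Conditions: In powder (4 equiv), THF/H2O (1:1), rt, 0.005 M
Reagents that add atoms: none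
Why: Indium inserts into one of the two equivalent allylic C–Br bonds and the allylindium adds through its substituted terminus to the ketone in a chair-like, metal-bridged transition state, which closes ring C (six-membered closure onto C=O) and gives 25; the remaining 2-substituted allyl bromide is metalated in turn and adds through a CH2 terminus to the aldehyde, which closes ring B (eight-membered closure; both CH2 termini give the same product) and leaves the exocyclic methylene. The closest known reaction type is the indium-mediated Barbier bis-allylation of a dicarbonyl compound with 3-bromo-2-(bromomethyl)prop-1-ene as a trimethylenemethane dianion equivalent in aqueous solvent. The tertiary carbinol centre and the neighbouring ring-fusion CH are controlled by the trans-disposed arms on ring D: in the chair that leads to the trans-fused hydrindane the alkenyl group on the ketone and the allyl unit are both equatorial and the carbonyl oxygen is axial, cis to the allyl unit as the cyclic transition state requires. The secondary carbinol formed at the former aldehyde carbon is not controlled and is deleted in steps 18 and 19. The step needs the ketone to react before the aldehyde, which ring size should secure (six-membered against ten-membered transition state for the first allylindium), and it needs ring closure to beat intermolecular allylation and protonolysis, which high dilution and the pre-organisation by the Z-enone and the cis-related oxygen and allyl groups on ring C should secure.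

Step 18
Reactants: 26 tetracyclic diol
Product: 27 O-phenyl thionocarbonate of the secondary (ring B) alcohol of 26
Conditions: PhOC(S)Cl, pyridine, DMAP (cat.), CH2Cl2, rt
Reagents that add atoms: O-phenyl chlorothionoformate (S=C(Cl)Oc1ccccc1)
Why: Thioacylation of the secondary alcohol (first half of the Barton–McCombie deoxygenation); the tertiary allylic alcohol is too hindered to react.

Step 19
Reactants: 27 O-phenyl thionocarbonate
Product: 28 exocyclic-methylene alcohol (target with C=CH2 in place of CH–CH3 in ring B)
Conditions: Bu3SnH (0.3 M), AIBN (cat.), toluene, 80 °C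
Reagents that add atoms: none
Why: Barton–McCombie radical deoxygenation; the high stannane concentration should trap the secondary radical before it can rearrange through either homoallylic alkene.

Step 20
Reactants: 28 exocyclic-methylene alcohol
Product: 29 target
Conditions: H2 (1 atm), [Ir(cod)(PCy3)(py)]PF6 (cat.), CH2Cl2, 0 °C to rt
Reagents that add atoms: none
Why: Hydroxyl-directed homogeneous hydrogenation: the iridium catalyst binds the tertiary alcohol and should add hydrogen to the exocyclic methylene from the hydroxyl-bearing face, so the new methyl is trans to OH across ring B; the tetrasubstituted alkene reacts far more slowly.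

**Compound list**

1 | (S)-limonene | CC1=CC[C@H](CC1)C(C)=C | starting material
2 | (4S)-1-methyl-4-(propan-2-yl)cyclohex-1-ene | CC1=CC[C@H](CC1)C(C)C | intermediate
3 | secondary ozonide of 2 | CC12OOC(O1)C[C@@H](C(C)C)CC2 | intermediate
4 | (3S)-6-oxo-3-(propan-2-yl)heptanal | O=CC[C@H](CCC(C)=O)C(C)C | intermediate
5 | (5R)-2-methyl-5-(propan-2-yl)cyclopent-1-ene-1-carbaldehyde | O=CC1=C(C)CC[C@@H]1C(C)C | intermediate
6 | [(5R)-2-methyl-5-(propan-2-yl)cyclopent-1-en-1-yl]methanol | OCC1=C(C)CC[C@@H]1C(C)C | intermediate
7 | mixed ketene acetal (1-methoxyvinyl ether of 6) | C=C(OC)OCC1=C(C)CC[C@@H]1C(C)C | intermediate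
8 | methyl 2-[(1R,3R)-1-methyl-2-methylidene-3-(propan-2-yl)cyclopentyl]acetate | COC(=O)C[C@@]1(C)CC[C@H](C(C)C)C1=C | intermediate
9 | B-alkyl-9-BBN adduct of 8 | COC(=O)C[C@@]1(C)CC[C@H](C(C)C)[C@@H]1CB1C2CCCC1CCC2 | intermediate
10 | methyl 2-[(1R,2S,3R)-2-(iodomethyl)-1-methyl-3-(propan-2-yl)cyclopentyl]acetate | COC(=O)C[C@@]1(C)CC[C@H](C(C)C)[C@@H]1CI | intermediate
11 | 2-[(1R,2S,3R)-2-(iodomethyl)-1-methyl-3-(propan-2-yl)cyclopentyl]acetaldehyde | O=CC[C@@]1(C)CC[C@H](C(C)C)[C@@H]1CI | intermediate
12 | (1R,2S,3R)-2-(iodomethyl)-1-methyl-3-(propan-2-yl)-1-(prop-2-en-1-yl)cyclopentane | C=CC[C@@]1(C)CC[C@H](C(C)C)[C@@H]1CI | intermediate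
13 | cyclopent-2-en-1-one | O=C1C=CCC1 | starting material
14 | methylzinc enolate of (R)-3-methylcyclopentanone | C[C@@H]1CCC(O[Zn]C)=C1 | intermediate
15 | trimethyl{[(3R)-3-methylcyclopent-1-en-1-yl]oxy}silane | C[C@@H]1CCC(O[Si](C)(C)C)=C1 | intermediate
16 | (2R,3R)-2-(hydroxymethyl)-3-methylcyclopentan-1-one | O=C1CC[C@@H](C)[C@@H]1CO | intermediate
17 | [(1R,2R)-2-methyl-5-oxocyclopentyl]methyl 2-bromopropanoate | O=C1CC[C@@H](C)[C@@H]1COC(=O)C(C)Br | intermediate
18 | (7R,7aR)-4a-hydroxy-4,7-dimethylhexahydrocyclopenta[c]pyran-3(1H)-one | O=C1OC[C@H]2[C@H](C)CCC2(O)C1C | intermediate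
19 | tertiary trifluoroacetate of 18 | O=C1OC[C@H]2[C@H](C)CCC2(OC(=O)C(F)(F)F)C1C | intermediate
20 | (7R,7aS)-4,7-dimethyl-5,6,7,7a-tetrahydrocyclopenta[c]pyran-3(1H)-one | CC1=C2CC[C@@H](C)[C@@H]2COC1=O | intermediate
21 | primary alkyllithium from 12 | C=CC[C@@]1(C)CC[C@H](C(C)C)[C@@H]1C[Li] | intermediate
22 | (3Z)-3-[(2S,3R)-2-(hydroxymethyl)-3-methylcyclopentylidene]-1-[(1S,2R,5R)-2-methyl-5-(propan-2-yl)-2-(prop-2-en-1-yl)cyclopentyl]butan-2-one | C=CC[C@@]1(C)CC[C@H](C(C)C)[C@@H]1CC(=O)/C(C)=C1/CC[C@@H](C)[C@@H]1CO | intermediate
23 | bis(bromomethyl)alkene (22 with CH2–CH=C(CH2Br)2 in place of allyl) | BrCC(CBr)=CC[C@@]1(C)CC[C@H](C(C)C)[C@@H]1CC(=O)/C(C)=C1/CC[C@@H](C)[C@@H]1CO | intermediate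
24 | Z-keto aldehyde (23 with CHO in place of CH2OH) | BrCC(CBr)=CC[C@@]1(C)CC[C@H](C(C)C)[C@@H]1CC(=O)/C(C)=C1/CC[C@@H](C)[C@@H]1C=O | intermediate
25 | ring C bromo aldehyde (trans-hydrindane tertiary alcohol carrying the 3-bromoprop-1-en-2-yl group and the ring A aldehyde) | C/C(=C1\CC[C@@H](C)[C@@H]1C=O)[C@@]1(O)C[C@H]2[C@@H](C(C)C)CC[C@]2(C)C[C@@H]1C(=C)CBr | intermediate
26 | tetracyclic diol (exocyclic methylene in ring B, secondary OH next to ring A, both epimers) | C/C1=C2\CC[C@@H](C)[C@@H]2C(O)CC(=C)[C@H]2C[C@@]3(C)CC[C@H](C(C)C)[C@@H]3C[C@]12O | intermediate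
27 | O-phenyl thionocarbonate of 26 (at the secondary OH) | C/C1=C2\CC[C@@H](C)[C@@H]2C(OC(=S)Oc4ccccc4)CC(=C)[C@H]2C[C@@]3(C)CC[C@H](C(C)C)[C@@H]3C[C@]12O | intermediate
28 | exocyclic-methylene alcohol (11-methylidene precursor of the target) | C/C1=C2\CC[C@@H](C)[C@@H]2CCC(=C)[C@H]2C[C@@]3(C)CC[C@H](C(C)C)[C@@H]3C[C@]12O | intermediate
29 | target | C/C1=C2\CC[C@@H](C)[C@@H]2CC[C@H](C)[C@H]2C[C@@]3(C)CC[C@H](C(C)C)[C@@H]3C[C@]12O | target

**Summary**

Total step count: 20. Longest linear sequence: 15 steps (steps 1–8 and 14–20).

Steps most likely to fail: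

1. Step 17. The keto aldehyde may enolise toward the conjugated ring A enal before it is allylated, the second allylindium may be protonated faster than the eight-membered ring closes, or the aldehyde may be allylated intermolecularly. Fallback, from 22 back to 26, with the two rings closed one after the other and the aldehyde made only after the ketone is gone: cross-metathesis of 22 with 2-(chloromethyl)-3-(trimethylsilyl)prop-1-ene (same ruthenium catalyst) would give the chloro allylsilane F1. Indium with NaI in DMF/H2O would allylate the ketone and close ring C to the hydroxy allylsilane F2. Dess–Martin oxidation of the primary alcohol would give the allylsilane aldehyde F3. Fluoride-promoted intramolecular Hosomi–Sakurai allylation (Bu4N Ph3SiF2, THF) would then close ring B under non-acidic conditions to 26.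

2. Step 15. Cross-metathesis to a trisubstituted alkene bearing two allylic bromides may stall through slow turnover, catalyst decay or homodimerisation of the terminal alkene. Fallback without metathesis, from 11 back to 23: Knoevenagel condensation of 11 with dimethyl malonate (piperidine, AcOH) would give the alkylidene malonate F4. i-Bu2AlH would reduce both esters to the 2-alkylidene-1,3-diol F5, and 2,2-dimethoxypropane with pyridinium tosylate would give the acetonide F6. Iodine–lithium exchange and addition to 20 under the step 14 conditions would give the hydroxy enone acetonide F7, and aqueous acetic acid would free the triol F8. Allylic-selective Corey–Kim bromination (N-bromosuccinimide, Me2S, CH2Cl2, −20 °C) would convert only the two allylic hydroxyls and give 23.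

3. Step 14. The alkyllithium may deprotonate the lactone at its γ-positions, add twice, or cyclise onto its own allyl group if the addition needs warming. Fallback with a different acyl donor, from 20 back to 22: 20 would be opened with MeNH(OMe)·HCl and i-PrMgCl to the Z-hydroxy Weinreb amide F9 and silylated (t-BuPh2SiCl, imidazole) to the silyl ether amide F10. Addition of 21 at −78 °C would stop at the stable chelate and give the silyl-protected enone F11, and HF·pyridine would release 22.

**Further compounds**

F1 | step 17 | chloro allylsilane (22 with CH2–CH=C(CH2Cl)CH2SiMe3 in place of allyl) | C[Si](C)(C)CC(CCl)=CC[C@@]1(C)CC[C@H](C(C)C)[C@@H]1CC(=O)/C(C)=C1/CC[C@@H](C)[C@@H]1CO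
F2 | step 17 | hydroxy allylsilane (ring C closed, 3-(trimethylsilyl)prop-1-en-2-yl group, ring A CH2OH) | C/C(=C1\CC[C@@H](C)[C@@H]1CO)[C@@]1(O)C[C@H]2[C@@H](C(C)C)CC[C@]2(C)C[C@@H]1C(=C)C[Si](C)(C)C
F3 | step 17 | allylsilane aldehyde (F2 with CHO in place of CH2OH) | C/C(=C1\CC[C@@H](C)[C@@H]1C=O)[C@@]1(O)C[C@H]2[C@@H](C(C)C)CC[C@]2(C)C[C@@H]1C(=C)C[Si](C)(C)C
F4 | step 15 | alkylidene malonate from 11 | COC(=O)C(=CC[C@@]1(C)CC[C@H](C(C)C)[C@@H]1CI)C(=O)OC
F5 | step 15 | 2-alkylidenepropane-1,3-diol | OCC(CO)=CC[C@@]1(C)CC[C@H](C(C)C)[C@@H]1CI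
F6 | step 15 | acetonide of F5 | CC1(C)OCC(CO1)=CC[C@@]2(C)CC[C@H](C(C)C)[C@@H]2CI
F7 | step 15 | hydroxy enone acetonide | CC1(C)OCC(CO1)=CC[C@@]2(C)CC[C@H](C(C)C)[C@@H]2CC(=O)/C(C)=C2/CC[C@@H](C)[C@@H]2CO
F8 | step 15 | triol (23 with OH in place of both Br) | OCC(CO)=CC[C@@]1(C)CC[C@H](C(C)C)[C@@H]1CC(=O)/C(C)=C1/CC[C@@H](C)[C@@H]1CO
F9 | step 14 | (2Z)-2-[(2S,3R)-2-(hydroxymethyl)-3-methylcyclopentylidene]-N-methoxy-N-methylpropanamide | C/C(C(=O)N(C)OC)=C1\CC[C@@H](C)[C@@H]1CO
F10 | step 14 | tert-butyldiphenylsilyl ether of F9 | C/C(C(=O)N(C)OC)=C1\CC[C@@H](C)[C@@H]1CO[Si](c2ccccc2)(c2ccccc2)C(C)(C)C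
F11 | step 14 | tert-butyldiphenylsilyl ether of 22 | C=CC[C@@]1(C)CC[C@H](C(C)C)[C@@H]1CC(=O)/C(C)=C1/CC[C@@H](C)[C@@H]1CO[Si](c2ccccc2)(c2ccccc2)C(C)(C)C
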